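The leftover here is small: partner exceeds solid substrate by 0.500 mM, so solid substrate is the limiting reagent.

    solid substrate ⇌ dissolved substrate, rate k1*(cs1 - [dissolved substrate]) while solid is left; crystals form when [dissolved substrate] > cs1 (cs1 = 4.3 mM, k1 = 0.00682 s⁻¹)
    dissolved substrate + partner → target (k2 = 0.0221 M⁻¹ s⁻¹)
    dissolved substrate + target → side product (k3 = 9.44 × 10⁻⁴ M⁻¹ s⁻¹)
    solid product ⇌ target, rate k4*(cs4 - [target]) while solid is left; crystals form when [target] > cs4 (cs4 = 3.4 mM, k4 = 0.0443 s⁻¹)

solid substrate 10 mM; partner 10.5 mM; time 6.0 h

- in percentages every species weighs as the solid substrate in it: one side product counts as two
- for target the solid product is counted in
- as a solid, counted per litre of solution: solid substrate, solid product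
- at the start none of the solid substrate is in solution
- dissolved substrate means what is dissolved; the solid is not counted in it
- run time (flask): 6.0 h

- target and solid product together at 6.0 h, in percent of the solid substrate charged
- concentration of dissolved substrate in solution at 3.0 h, in percent of saturation
- the change that raises the amount of target and solid product together at 6.0 h, in percent of the solid substrate charged most ("none" if none brings more than 2 percentage points) (north-west / south-east / south-west / north-east / none)
- amount of target and solid product together at 6.0 h, in percent of the solid substrate charged, after south-east

- north-west: doubling the solubility in step 4, all else as stated
- south-east: doubling the dissolution coefficient of step 1, all else as stated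
- south-west: doubling the amount of partner, all else as stated
- north-east: doubling the dissolution coefficient of step 4, all else as stated

I carry one quantity, the coupling clock 2.92 h: one over the coupling constant times the solubility of the substrate, which is the time in which a saturated solution thins the partner by a factor e. Dissolution takes 2.44 min, far shorter than the clock, so I hold dissolved substrate at saturation and the partner decays pseudo-first-order.

Target plus solid product therefore starts at 3.59 mM h⁻¹ and bends over. Crystals of solid product begin at 1.14 h, but that only moves target between its forms, so the curve shows no mark. The knee comes when the coupled amount equals the charge minus the solubility, at 2.29 h. After it I treat substrate and partner as equal, so dissolved substrate falls as a hyperbola, the solubility over one plus elapsed time per clock. That gives saturation 80.4% and, with 1.89 mM still dissolved at the end, y 81.1%. I drop the side step, which with target at its solubility and partner as charged runs at 1.38% of the coupling rate.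

Faster dissolution moves the knee by half the fill time, worth 0.058 percentage points, so yb is 81.1%. Doubled partner brings the knee to 0.926 h and then a first-order tail, worth 18 points. The changes to the target crystals bear on dissolved target, which feeds the side step I have dropped, so this reckoning scores them zero, and the pick is south-west.

The forecast says y 80%, sat 78.5%, best south-west, yb 80.2%, because “The yield is therefore limited by the coupling rate”. My y stands higher than its figure, and so does my saturation.

The flask gives y 80.1%, sat 78.5%, best south-west, yb 80.2%. Side product stands at 3.88% at 6.00 h. The flask charged with 40 mM of solid substrate still holds 65.9% as solid at 6.00 h, so it stays on the saturated stretch. There the clock puts the partner left at 12.8%, and that flask shows 13%.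

The constants used here were drawn at random within sensible limits; no experiment stands behind them.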